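Atom labels Cn use iridal numbering: C1 = CHO, C2=C7 the enal olefin, C3–C5 the hydroxypropyl arm, C6–C11 the ring, C12–C24 the side chain. The target is 6R,10S,11S,16R.

Assumption: (R)-3,3′-Br2-BINOL is taken to give Re-face addition in step 7. If the sense is reversed, the commercial (S)-catalyst is used instead.

## Retrosynthetic overview

1. The enal comes from MnO2 oxidation and desilylation of 23. The hydroxypropyl arm is built from the lactone carbonyl C5 of bridged lactone 20, plus CH2 (Wittig), plus CO (hydroformylation).
2. Key step: C6–C7 is closed by a lactone-templated intramolecular Pd enolate alkenylation of a preformed (Z)-tetrasubstituted alkenyl bromide (19 → 20). The tether fixes C6 and the coupling keeps the Z-C2=C7 geometry.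
3. C13–C14 is made by B-alkyl Suzuki coupling of vinyl lactone 11 with (R)-vinyl iodide 18, which comes from geranyl chloride, iodomethacrolein and a CBS reduction.
4. C10–C11: both fully substituted centres are set in one catalytic asymmetric allylboration of methyl ketone 6 with the (E)-γ,γ-disubstituted allylboronic acid 9.
5. Ring order: temporary γ-lactone, then the cyclohexane (as a 6-oxabicyclo[3.2.1]octanone), then the lactone is opened.

## Route

### Fragment A: ketone 6 (steps 1–4)

**Step 1**
- Reactants: 1 propargyl alcohol; 2 2-(2-bromoethyl)-2-methyl-1,3-dioxolane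
- Product: 3 5-(2-methyl-1,3-dioxolan-2-yl)pent-2-yn-1-ol
- Conditions: LiNH2 (2.2 equiv), NH3(l)/THF, −33 °C; then 2; NH4Cl
- Reagents that add atoms: none (both partners are numbered reactants)
- Why: Acetylide SN2 alkylation of the O,C-dianion, in which only the carbon nucleophile alkylates the primary bromide and the ketal masks the future C10 ketone.

**Step 2**
- Reactants: 3
- Product: 4 (Z)-3-bromo-2-methyl-5-(2-methyl-1,3-dioxolan-2-yl)pent-2-en-1-ol
- Conditions: MeMgBr (3.5 equiv), CuI (20 mol %), THF, −20 → 25 °C; then BrCl2C–CCl2Br, −40 → 0 °C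
- Reagents that add atoms: methylmagnesium bromide, C[Mg]Br; 1,2-dibromotetrachloroethane, ClC(Cl)(Br)C(Cl)(Cl)Br
- Why: Duboudin-type alkoxide-directed anti-carbomagnesiation puts Me on C2 and holds Mg on C7 in a five-membered Mg-alkoxide chelate, so brominolysis with retention gives only the alkene with Br cis to CH2OH, which is the future Z-C2=C7 geometry.

**Step 3**
- Reactants: 4
- Product: 5 pivalate of 4
- Conditions: PivCl, pyridine, DMAP (cat.), CH2Cl2, 0 °C → rt
- Reagents that add atoms: pivaloyl chloride, CC(C)(C)C(=O)Cl
- Why: Standard O-acylation; the pivalate has no α-H, so it is inert to the amide base of step 16, and it is removed without an extra step by DIBAL-H in step 17.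

**Step 4**
- Reactants: 5
- Product: 6 (Z)-3-bromo-2-methyl-6-oxohept-2-en-1-yl pivalate
- Conditions: PPTS (20 mol %), acetone/H2O 10:1, 55 °C
- Reagents that add atoms: water, O
- Why: Mild acid ketal hydrolysis that does not affect the hindered ester or the alkenyl bromide.

### Fragment B: allylboronic acid 9 (steps 5–6)

**Step 5**
- Reactants: 7 but-3-yn-1-ol
- Product: 8 (E)-3-methylpent-2-ene-1,5-diol
- Conditions: Me3Al (3 equiv), Cp2ZrCl2 (25 mol %), CH2Cl2, 0 → 23 °C; concentrate; n-BuLi, THF/hexane, −78 → 0 °C; (CH2O)n, rt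
- Reagents that add atoms: trimethylaluminium, C[Al](C)C; paraformaldehyde (as formaldehyde), C=O
- Why: Negishi Zr-catalysed syn-carboalumination places Me and Al cis, and hydroxymethylation of the alkenylalanate with retention gives the E-olefin with CH2CH2OH trans to CH2OH.

**Step 6**
- Reactants: 8
- Product: 9 [(E)-5-hydroxy-3-methylpent-2-en-1-yl]boronic acid
- Conditions: B2(OH)4 (1.2 equiv), H2PdCl4 (5 mol %), DMSO/H2O, rt, Ar
- Reagents that add atoms: tetrahydroxydiboron, OB(O)B(O)O
- Why: Pd-catalysed direct borylation of the allylic alcohol via π-allyl-Pd gives the linear allylboronic acid with retained E geometry, as for geraniol and nerol, and the homoallylic OH is not ionised.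

### Union of A and B (steps 7–8)

**Step 7**
- Reactants: 6; 9
- Product: 10 (2Z,6S,7R)-3-bromo-6-hydroxy-7-(2-hydroxyethyl)-2,6,7-trimethylnona-2,8-dien-1-yl pivalate (iridal C10 = S; C11 has the target's spatial arrangement but is labelled R here because vinyl outranks CH2CH2OH)
- Conditions: 9 (1.5 equiv), (R)-3,3′-Br2-BINOL (20 mol %), t-BuOH (3 equiv), 3 Å MS, toluene, 0 °C, 48 h
- Reagents that add atoms: none
- Why: This is a BINOL-catalysed asymmetric allylboration of a ketone through a closed chair Zimmerman–Traxler transition state, in which the E-olefin puts CH2CH2OH equatorial and Me axial, the ketone puts its long chain equatorial and Me axial (giving the Me26/Me27-anti, C9/C12-anti relationship of the target), and the chiral boronate selects the Re face to give 10S.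

**Step 8**
- Reactants: 10
- Product: 11 (Z)-3-bromo-5-[(2S,3R)-3-ethenyl-2,3-dimethyl-5-oxooxolan-2-yl]-2-methylpent-2-en-1-yl pivalate (γ-lactone O10–C5(=O)–C6H2–C11–C10)
- Conditions: TEMPO (20 mol %), PhI(OAc)2 (3 equiv), CH2Cl2, rt
- Reagents that add atoms: none
- Why: TEMPO/BAIB oxidative lactonisation of the 1,4-diol proceeds through aldehyde, five-membered lactol and lactone, and it leaves both stereocentres, the vinyl group and the bromide unchanged.

### Fragment C: vinyl iodide 18 (steps 9–14)

**Step 9**
- Reactants: 1 propargyl alcohol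
- Product: 12 (E)-3-iodo-2-methylprop-2-en-1-ol
- Conditions: Me3Al (3 equiv), Cp2ZrCl2 (25 mol %), CH2Cl2, 0 → 23 °C; I2, THF, −30 °C
- Reagents that add atoms: trimethylaluminium, C[Al](C)C; iodine, II
- Why: Negishi syn-carboalumination followed by iodinolysis with retention fixes the future E-C14=C15 olefin.

**Step 10**
- Reactants: 12
- Product: 13 (E)-3-iodo-2-methylprop-2-enal
- Conditions: MnO2 (15 equiv), CH2Cl2, rt
- Reagents that add atoms: none
- Why: Chemoselective allylic alcohol oxidation without E/Z erosion.

**Step 11**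
- Reactants: 13; 14 geranyl chloride
- Product: 15 rac-(1E,5E)-1-iodo-2,6,10-trimethylundeca-1,5,9-trien-3-ol
- Conditions: BaI2, Li biphenylide (2 equiv), THF, rt; 14 (slight excess over Ba*), −78 °C; then 13, −78 °C
- Reagents that add atoms: none
- Why: Yamamoto allylbarium addition is α-selective and the reagent is configurationally stable at −78 °C, so it gives the linear 1,2-adduct with the E-C18=C19 bond retained, and consuming all the active Ba with 14 protects the C–I bond.

**Step 12**
- Reactants: 15
- Product: 16 (1E,5E)-1-iodo-2,6,10-trimethylundeca-1,5,9-trien-3-one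
- Conditions: Dess–Martin periodinane, NaHCO3, CH2Cl2, 0 °C
- Reagents that add atoms: none
- Why: Buffered neutral oxidation avoids migration of the β,γ-double bond into conjugation.

**Step 13**
- Reactants: 16
- Product: 17 (R,1E,5E)-1-iodo-2,6,10-trimethylundeca-1,5,9-trien-3-ol
- Conditions: (S)-Me-CBS (0.5 equiv), catecholborane (2 equiv), toluene, −78 °C
- Reagents that add atoms: none
- Why: In the Corey–Bakshi–Shibata reduction the α-branched iodoalkenyl group acts as the large substituent and CH2-allyl as the small one, so the (S)-catalyst gives the 16R carbinol, and catecholborane at −78 °C does not hydroborate the trisubstituted alkenes.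

**Step 14**
- Reactants: 17
- Product: 18 TBS ether of 17
- Conditions: TBSCl, imidazole, DMF, rt
- Reagents that add atoms: tert-butyldimethylsilyl chloride, CC(C)(C)[Si](C)(C)Cl
- Why: Standard silylation; the TBS group keeps C16–OH out of the MnO2 oxidation in step 20.

### Coupling, ring closure and endgame (steps 15–21)

**Step 15**
- Reactants: 11; 18
- Product: 19 γ-lactone carrying the full C12–C24 side chain (16-OTBS), the C7 bromide and C1-OPiv (10S,11S,16R)
- Conditions: 11, 9-BBN-H (1.3 equiv), THF, rt; then 18 (1.1 equiv), PdCl2(dppf) (5 mol %), AsPh3 (10 mol %), Cs2CO3, DMF/H2O, rt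
- Reagents that add atoms: none
- Why: In this B-alkyl Suzuki–Miyaura coupling 9-BBN adds only to the monosubstituted vinyl (B on C13), and at rt Pd inserts into the unhindered C–I of 18 far faster than into the tetrasubstituted C–Br, giving C13–C14 with E geometry retained.

**Step 16 (key step)**
- Reactants: 19
- Product: 20 bridged lactone, (6R,10S,11S,16R,2(7)Z)-2-[1-(pivaloyloxy)propan-2-ylidene]-5,8-dimethyl-8-(side chain)-6-oxabicyclo[3.2.1]octan-7-one
- Conditions: LiHMDS (1.2 equiv), THF, −78 °C; ZnCl2 (1.3 equiv), → 0 °C; Pd(dba)2 (10 mol %), Q-Phos (10 mol %), THF (0.01 M), 65 °C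
- Reagents that add atoms: none
- Why: Proposed new method: the Reformatsky-type zinc enolate of the γ-lactone transmetalates to the alkenyl-Pd(II) bromide formed by stereoretentive oxidative addition, and reductive elimination closes the six-membered ring; because C7 is tethered to C10 it can reach only the enolate face cis to C9, which fixes 6R (C5 cis to O10), the olefin geometry is retained, and the bridgehead product cannot re-enolise; the closest known chemistry is Pd-catalysed α-alkenylation of ester and ketone enolates, including the intramolecular variants that give bridged bicycles.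

**Step 17**
- Reactants: 20
- Product: 21 bridged lactol with free C1–OH (anomeric mixture)
- Conditions: DIBAL-H (5 equiv), CH2Cl2, −78 °C; Rochelle salt
- Reagents that add atoms: none
- Why: The lactone stops at the stable aluminium hemiacetal at −78 °C while the pivalate is cleaved reductively in the same operation, and the TBS ether and all olefins are inert.

**Step 18**
- Reactants: 21
- Product: 22 C6-vinyl diol (C10–OH and C1–OH free, 16-OTBS)
- Conditions: Ph3PCH3Br (6 equiv), KHMDS (5.5 equiv), THF, 0 → 40 °C
- Reagents that add atoms: methyltriphenylphosphonium bromide, C[P+](c1ccccc1)(c1ccccc1)c1ccccc1.[Br-]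
- Why: Wittig methylenation of the open hydroxy-aldehyde with a small unstabilised ylide tolerates the hindered site, outruns C6 epimerisation, and gives a non-electrophilic alkene to which O10 cannot add in an oxa-Michael sense.

**Step 19**
- Reactants: 22
- Product: 23 16-O-TBS triol (C1–OH, C3–OH, C10–OH)
- Conditions: Rh(acac)(CO)2 (2 mol %), Xantphos (8 mol %), CO/H2 1:1 (10 bar), toluene, 60 °C; vent; NaBH4, MeOH, 0 °C
- Reagents that add atoms: carbon monoxide, [C-]#[O+]
- Why: Linear-selective Rh/wide-bite-angle hydroformylation acts only on the α-branched monosubstituted vinyl (the tri- and tetrasubstituted alkenes do not bind), adding C3, and in situ borohydride reduction gives the 3-hydroxypropyl arm.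

**Step 20**
- Reactants: 23
- Product: 24 16-O-TBS-isoiridogermanal
- Conditions: MnO2 (30 equiv), CH2Cl2, rt
- Reagents that add atoms: none
- Why: MnO2 oxidises only the allylic C1–OH, because C3–OH is saturated, C10–OH is tertiary and C16–O is silylated, and the Z-enal geometry is unchanged.

**Step 21**
- Reactants: 24
- Product: 25 isoiridogermanal
- Conditions: HF·pyridine, pyridine, THF, 0 °C → rt
- Reagents that add atoms: none
- Why: Buffered fluoride desilylation is non-basic, so it causes no γ-deprotonation or E/Z scrambling of the enal, and it is too mild to ionise the allylic or tertiary alcohols.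

**Where each stereoelement is set**

| Element | Set in |
|---|---|
| C10 and C11 | step 7 |
| C6 | step 16 |
| C16 | step 13 |
| Z-C2=C7 | step 2, retained in step 16 |
| E-C14=C15 | step 9, retained in step 15 |
| E-C18=C19 | from 14, retained in step 11 |

## Compound list

1 | propargyl alcohol | C#CCO | starting material
2 | 2-(2-bromoethyl)-2-methyl-1,3-dioxolane | CC1(CCBr)OCCO1 | starting material
3 | 5-(2-methyl-1,3-dioxolan-2-yl)pent-2-yn-1-ol | CC1(CCC#CCO)OCCO1 | intermediate
4 | (Z)-3-bromo-2-methyl-5-(2-methyl-1,3-dioxolan-2-yl)pent-2-en-1-ol | CC1(CC/C(Br)=C(\C)CO)OCCO1 | intermediate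
5 | pivalate of 4 | CC1(CC/C(Br)=C(\C)COC(=O)C(C)(C)C)OCCO1 | intermediate
6 | (Z)-3-bromo-2-methyl-6-oxohept-2-en-1-yl pivalate | CC(=O)CC/C(Br)=C(\C)COC(=O)C(C)(C)C | intermediate
7 | but-3-yn-1-ol | C#CCCO | starting material
8 | (E)-3-methylpent-2-ene-1,5-diol | OCC/C(C)=C/CO | intermediate
9 | [(E)-5-hydroxy-3-methylpent-2-en-1-yl]boronic acid | OCC/C(C)=C/CB(O)O | intermediate
10 | (2Z,6S,7R)-3-bromo-6-hydroxy-7-(2-hydroxyethyl)-2,6,7-trimethylnona-2,8-dien-1-yl pivalate | C=C[C@@](C)(CCO)[C@@](C)(O)CC/C(Br)=C(\C)COC(=O)C(C)(C)C | intermediate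
11 | (Z)-3-bromo-5-[(2S,3R)-3-ethenyl-2,3-dimethyl-5-oxooxolan-2-yl]-2-methylpent-2-en-1-yl pivalate | C=C[C@@]1(C)CC(=O)O[C@@]1(C)CC/C(Br)=C(\C)COC(=O)C(C)(C)C | intermediate
12 | (E)-3-iodo-2-methylprop-2-en-1-ol | OC/C(C)=C/I | intermediate
13 | (E)-3-iodo-2-methylprop-2-enal | O=C/C(C)=C/I | intermediate
14 | geranyl chloride | CC(C)=CCC/C(C)=C/CCl | starting material
15 | rac-(1E,5E)-1-iodo-2,6,10-trimethylundeca-1,5,9-trien-3-ol | CC(C)=CCC/C(C)=C/CC(O)/C(C)=C/I | intermediate
16 | (1E,5E)-1-iodo-2,6,10-trimethylundeca-1,5,9-trien-3-one | CC(C)=CCC/C(C)=C/CC(=O)/C(C)=C/I | intermediate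
17 | (R,1E,5E)-1-iodo-2,6,10-trimethylundeca-1,5,9-trien-3-ol | CC(C)=CCC/C(C)=C/C[C@@H](O)/C(C)=C/I | intermediate
18 | TBS ether of 17 | CC(C)=CCC/C(C)=C/C[C@@H](O[Si](C)(C)C(C)(C)C)/C(C)=C/I | intermediate
19 | side-chain γ-lactone (10S,11S,16R; C7–Br, C1–OPiv) | CC(C)=CCC/C(C)=C/C[C@@H](O[Si](C)(C)C(C)(C)C)/C(C)=C/CC[C@@]1(C)CC(=O)O[C@@]1(C)CC/C(Br)=C(\C)COC(=O)C(C)(C)C | intermediate
20 | bridged 6-oxabicyclo[3.2.1]octan-7-one (6R,10S,11S,16R; Z-alkylidene) | CC(C)=CCC/C(C)=C/C[C@@H](O[Si](C)(C)C(C)(C)C)/C(C)=C/CC[C@@]1(C)[C@@H]2C(=O)O[C@@]1(C)CC/C2=C(\C)COC(=O)C(C)(C)C | intermediate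
21 | bridged lactol, C1–OH free (anomers) | CC(C)=CCC/C(C)=C/C[C@@H](O[Si](C)(C)C(C)(C)C)/C(C)=C/CC[C@@]1(C)[C@@H]2C(O)O[C@@]1(C)CC/C2=C(\C)CO | intermediate
22 | C6-vinyl diol (16-OTBS) | CC(C)=CCC/C(C)=C/C[C@@H](O[Si](C)(C)C(C)(C)C)/C(C)=C/CC[C@@]1(C)[C@H](C=C)/C(=C(/C)CO)CC[C@]1(C)O | intermediate
23 | 16-O-TBS triol (C1–OH, C3–OH, C10–OH) | CC(C)=CCC/C(C)=C/C[C@@H](O[Si](C)(C)C(C)(C)C)/C(C)=C/CC[C@@]1(C)[C@H](CCCO)/C(=C(/C)CO)CC[C@]1(C)O | intermediate
24 | 16-O-TBS-isoiridogermanal | CC(C)=CCC/C(C)=C/C[C@@H](O[Si](C)(C)C(C)(C)C)/C(C)=C/CC[C@@]1(C)[C@H](CCCO)/C(=C(/C)C=O)CC[C@]1(C)O | intermediate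
25 | isoiridogermanal | CC(C)=CCC/C(C)=C/C[C@@H](O)/C(C)=C/CC[C@@]1(C)[C@H](CCCO)/C(=C(/C)C=O)CC[C@]1(C)O | target

## Step count

- Total steps: 21.
- Longest linear sequence: 13. This is reached by two equal paths: steps 1–4, 7, 8, 15–21, and steps 9–14, 15–21.

## Steps most likely to fail

1. **Step 7.** The risk is poor Me versus CH2CH2R discrimination and low ee for a dialkyl ketone.
   - Fallback: set the two centres separately.
   - C10 is made alone by enantioselective addition to ketone 6, and the product is converted to the 5,5-disubstituted butenolide that already carries a C12–C13 hydroxyethyl handle on C11.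
   - C11 is then created by substrate-controlled Me2CuLi conjugate addition anti to the larger C9 chain.
   - The handle is coupled to 18 by an sp3–sp2 Negishi reaction.
2. **Step 16.** The risks are a hindered reductive elimination, possible π-allyl ionisation of the allylic pivalate, and allene formation.
   - Fallback: drop the cross-coupling and raise C1 to the ester level, giving a (Z)-β-bromo-α-methyl enoate.
   - The ring is closed by metal-free anionic addition–elimination of the lactone enolate, which uses the same tether control at C6.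
   - DIBAL-H in step 17 then reduces the enoate to the C1 alcohol.
3. **Step 19.** The risks are isomerisation of the doubly allylic C6-vinyl group into a conjugated diene and sluggish reaction at the hindered site.
   - Fallback: replace the methylenation and carbonylation sequence.
   - Lactol 21 is olefinated with Ph3P=CHCO2Me under neutral conditions.
   - The enoate is then reduced by CuH conjugate reduction and the ester by DIBAL-H, giving the same hydroxypropyl arm at the cost of one extra step.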